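**Retrosynthetic overview**
1. The sulfate goes on last: target ⇐ phenol (bromoiesol A) + SO3·pyridine; the phenol OH of ring A ⇐ formyl group by Baeyer–Villiger oxidation (CHO = masked OH).
2. Ring B–O–ring C bond ⇐ Br/OAr-flanked tribromophenol + (2,4-dibromophenyl)(trimethoxyphenyl)iodonium salt; the third bromine of ring B is placed just before by OH-directed ortho-bromination.
3. Ring A–O–ring B bond ⇐ conjugate addition–elimination (SNAr) of mono-MOM-protected 4,5-dibromocatechol to 3,5-dibromo-2-fluorobenzaldehyde.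
4. Mono-protected 4,5-dibromocatechol ⇐ 3,4-dibromophenol + formaldehyde. This aldol-type ortho-hydroxymethylation/formylation is the only C–C bond made; the carbon is later excised by Baeyer–Villiger oxidation, which differentiates the two catechol oxygens.
5. No ring is constructed. All three benzene rings are bought and joined in the order B, then A–O–B, then A–O–B–O–C.

Assumption: the target is achiral (no stereocentre), so there is no configuration to set; it is delivered as the free hydrogen sulfate drawn, kept cold (its salts are the storable form).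

**Route**

Step 1
Reactants: 1 3,4-dibromophenol; 2 paraformaldehyde
Product: 4 4,5-dibromo-2-hydroxybenzaldehyde, via magnesium salicyl alcoholate 3 (not isolated)
Conditions: (CH2O)n (3 equiv), MgCl2 (2 equiv), Et3N (2 equiv), MeCN, reflux; 1 M HCl work-up
Reagents that add atoms: none
Why: Casnati–Skattebøl ortho-formylation, in which the magnesium phenoxide adds as an enolate through its less hindered ortho carbon to formaldehyde (aldol-type C–C bond formation) to give 3, and an Oppenauer-type hydride transfer to a second formaldehyde then gives the aldehyde.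

Step 2
Reactants: 4 4,5-dibromo-2-hydroxybenzaldehyde
Product: 5 4,5-dibromo-2-(methoxymethoxy)benzaldehyde
Conditions: MOMCl, i-Pr2NEt, CH2Cl2, 0 °C → rt
Reagents that add atoms: chloromethyl methyl ether (MOMCl), COCCl
Why: Williamson-type O-alkylation (MOM protection) masks the phenol so that it survives the peracid and the basic ether formation and can later be freed by acid without harming an aldehyde.

Step 3
Reactants: 5 4,5-dibromo-2-(methoxymethoxy)benzaldehyde
Product: 7 4,5-dibromo-2-(methoxymethoxy)phenol, via aryl formate 6 (not isolated)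
Conditions: mCPBA, CH2Cl2, rt → 40 °C; then K2CO3 (cat.), MeOH, rt
Reagents that add atoms: mCPBA, O=C(OO)c1cccc(Cl)c1
Why: Baeyer–Villiger (Dakin-type) oxidation in which the ortho-alkoxy aryl group migrates in preference to hydrogen, and methanolysis of formate 6 then leaves a catechol with one oxygen free and one protected.

Step 4
Reactants: 7 4,5-dibromo-2-(methoxymethoxy)phenol; 8 3,5-dibromo-2-fluorobenzaldehyde
Product: 9 3,5-dibromo-2-[4,5-dibromo-2-(methoxymethoxy)phenoxy]benzaldehyde
Conditions: K2CO3, DMF, 90 °C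
Reagents that add atoms: none
Why: Nucleophilic aromatic substitution, i.e. conjugate (Michael-type) addition of the phenoxide to the formyl-activated C–F carbon and loss of fluoride from the Meisenheimer enolate; both bromines are meta to the carbonyl and stay.

Step 5
Reactants: 9 3,5-dibromo-2-[4,5-dibromo-2-(methoxymethoxy)phenoxy]benzaldehyde
Product: 10 3,5-dibromo-2-(4,5-dibromo-2-hydroxyphenoxy)benzaldehyde
Conditions: 3 M HCl (aq), THF, 50 °C
Reagents that add atoms: none
Why: Acid-catalysed acetal hydrolysis removes the MOM group and leaves the diaryl ether, the aryl bromides and the non-enolisable aldehyde untouched.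

Step 6
Reactants: 10 3,5-dibromo-2-(4,5-dibromo-2-hydroxyphenoxy)benzaldehyde
Product: 11 3,5-dibromo-2-(3,4,5-tribromo-2-hydroxyphenoxy)benzaldehyde
Conditions: Br2 (1.05 equiv), AcOH, rt
Reagents that add atoms: bromine, BrBr
Why: Electrophilic aromatic bromination directed by the free OH to its only open ortho position, while ring A is deactivated by CHO and has no free position ortho or para to its oxygen.

Step 7
Reactants: 12 2,4-dibromo-1-iodobenzene; 13 1,3,5-trimethoxybenzene
Product: 15 (2,4-dibromophenyl)(2,4,6-trimethoxyphenyl)iodonium tosylate, via Koser-type iodane 14 (not isolated)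
Conditions: mCPBA, TsOH·H2O, MeCN, 77 °C; then 13, 77 °C → rt; Et2O trituration
Reagents that add atoms: p-toluenesulfonic acid, Cc1ccc(cc1)S(=O)(=O)O; mCPBA, O=C(OO)c1cccc(Cl)c1 (its oxygen is carried only by 14)
Why: One-pot oxidation of the aryl iodide to a hydroxy(tosyloxy)-λ3-iodane followed by electrophilic aromatic substitution on trimethoxybenzene gives the unsymmetrical diaryliodonium salt, with the aryl position fixed by the iodide.

Step 8
Reactants: 11 3,5-dibromo-2-(3,4,5-tribromo-2-hydroxyphenoxy)benzaldehyde; 15 (2,4-dibromophenyl)(2,4,6-trimethoxyphenyl)iodonium tosylate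
Product: 16 3,5-dibromo-2-[3,4,5-tribromo-2-(2,4-dibromophenoxy)phenoxy]benzaldehyde
Conditions: t-BuOK (1.05 equiv), THF, 0 °C; then 15 (1.2 equiv), rt → 40 °C
Reagents that add atoms: none
Why: Metal-free O-arylation with a diaryliodonium salt (ligand coupling at iodine(III)) tolerates the di-ortho-substituted phenoxide and transfers the electron-poorer ortho-bromo aryl group, not the trimethoxyphenyl dummy ligand.

Step 9
Reactants: 16 3,5-dibromo-2-[3,4,5-tribromo-2-(2,4-dibromophenoxy)phenoxy]benzaldehyde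
Product: 18 3,5-dibromo-2-[3,4,5-tribromo-2-(2,4-dibromophenoxy)phenoxy]phenol (bromoiesol A), via aryl formate 17 (not isolated)
Conditions: mCPBA (3 equiv), CH2Cl2, 40 °C; then K2CO3 (cat.), MeOH, rt
Reagents that add atoms: mCPBA, O=C(OO)c1cccc(Cl)c1
Why: Baeyer–Villiger oxidation with aryl migration assisted by the ortho aryloxy oxygen turns the formyl group into formate 17, which is methanolysed to the phenol.

Step 10
Reactants: 18 3,5-dibromo-2-[3,4,5-tribromo-2-(2,4-dibromophenoxy)phenoxy]phenol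
Product: 20 3,5-dibromo-2-[3,4,5-tribromo-2-(2,4-dibromophenoxy)phenoxy]phenyl hydrogen sulfate (bromoiesol A sulfate), via pyridinium aryl sulfate 19 (not isolated)
Conditions: SO3·pyridine (5 equiv), pyridine, 50 °C; then Dowex 50W (H+ form), MeOH/H2O, 0 °C
Reagents that add atoms: sulfur trioxide–pyridine complex, O=S(=O)([O-])[n+]1ccccc1
Why: O-Sulfonation of the phenol by the SO3·pyridine complex gives the pyridinium sulfate, and cation exchange then delivers the hydrogen sulfate.

**Compound list**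
1 | 3,4-dibromophenol | Oc1ccc(Br)c(Br)c1 | starting material
2 | paraformaldehyde (formaldehyde source, monomer shown) | C=O | starting material
3 | 4,5-dibromo-2-(hydroxymethyl)phenol, present as its magnesium phenoxide | OCc1cc(Br)c(Br)cc1O | intermediate
4 | 4,5-dibromo-2-hydroxybenzaldehyde | O=Cc1cc(Br)c(Br)cc1O | intermediate
5 | 4,5-dibromo-2-(methoxymethoxy)benzaldehyde | COCOc1cc(Br)c(Br)cc1C=O | intermediate
6 | 4,5-dibromo-2-(methoxymethoxy)phenyl formate | COCOc1cc(Br)c(Br)cc1OC=O | intermediate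
7 | 4,5-dibromo-2-(methoxymethoxy)phenol | COCOc1cc(Br)c(Br)cc1O | intermediate
8 | 3,5-dibromo-2-fluorobenzaldehyde | O=Cc1cc(Br)cc(Br)c1F | starting material
9 | 3,5-dibromo-2-[4,5-dibromo-2-(methoxymethoxy)phenoxy]benzaldehyde | COCOc1cc(Br)c(Br)cc1Oc1c(Br)cc(Br)cc1C=O | intermediate
10 | 3,5-dibromo-2-(4,5-dibromo-2-hydroxyphenoxy)benzaldehyde | Oc1cc(Br)c(Br)cc1Oc1c(Br)cc(Br)cc1C=O | intermediate
11 | 3,5-dibromo-2-(3,4,5-tribromo-2-hydroxyphenoxy)benzaldehyde | Oc1c(Br)c(Br)c(Br)cc1Oc1c(Br)cc(Br)cc1C=O | intermediate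
12 | 2,4-dibromo-1-iodobenzene | Brc1ccc(I)c(Br)c1 | starting material
13 | 1,3,5-trimethoxybenzene | COc1cc(OC)cc(OC)c1 | starting material
14 | [hydroxy(tosyloxy)iodo]-2,4-dibromobenzene (Koser-type iodane) | Cc1ccc(cc1)S(=O)(=O)OI(O)c1ccc(Br)cc1Br | intermediate
15 | (2,4-dibromophenyl)(2,4,6-trimethoxyphenyl)iodonium 4-methylbenzenesulfonate | COc1cc(OC)c([I+]c2ccc(Br)cc2Br)c(OC)c1.Cc1ccc(cc1)S(=O)(=O)[O-] | intermediate
16 | 3,5-dibromo-2-[3,4,5-tribromo-2-(2,4-dibromophenoxy)phenoxy]benzaldehyde | O=Cc1cc(Br)cc(Br)c1Oc1cc(Br)c(Br)c(Br)c1Oc1ccc(Br)cc1Br | intermediate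
17 | 3,5-dibromo-2-[3,4,5-tribromo-2-(2,4-dibromophenoxy)phenoxy]phenyl formate | O=COc1cc(Br)cc(Br)c1Oc1cc(Br)c(Br)c(Br)c1Oc1ccc(Br)cc1Br | intermediate
18 | 3,5-dibromo-2-[3,4,5-tribromo-2-(2,4-dibromophenoxy)phenoxy]phenol (bromoiesol A) | Oc1cc(Br)cc(Br)c1Oc1cc(Br)c(Br)c(Br)c1Oc1ccc(Br)cc1Br | intermediate
19 | pyridinium 3,5-dibromo-2-[3,4,5-tribromo-2-(2,4-dibromophenoxy)phenoxy]phenyl sulfate | [O-]S(=O)(=O)Oc1cc(Br)cc(Br)c1Oc1cc(Br)c(Br)c(Br)c1Oc1ccc(Br)cc1Br.c1cc[nH+]cc1 | intermediate
20 | 3,5-dibromo-2-[3,4,5-tribromo-2-(2,4-dibromophenoxy)phenoxy]phenyl hydrogen sulfate (bromoiesol A sulfate) | O=S(=O)(O)Oc1cc(Br)cc(Br)c1Oc1cc(Br)c(Br)c(Br)c1Oc1ccc(Br)cc1Br | target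

**Step count and risks**

Total steps: 10. Longest linear sequence: 9 (steps 1–6 and 8–10 from compound 1); step 7 is a one-step side branch.

Most at risk, first, is the O-arylation of step 8. The phenoxide of 11 is flanked by Br and an aryloxy group, and under base the formyl-activated ring A could in principle migrate between the two catechol oxygens (Smiles rearrangement), so the reaction is kept at or below 40 °C. The fallback sets out from 11: SNAr with 2-bromo-1-fluoro-4-nitrobenzene (K2CO3, DMF, 40–50 °C) gives 3,5-dibromo-2-[3,4,5-tribromo-2-(2-bromo-4-nitrophenoxy)phenoxy]benzaldehyde F1. Reduction with SnCl2·2H2O (EtOH, 60 °C) gives 2-[2-(4-amino-2-bromophenoxy)-3,4,5-tribromophenoxy]-3,5-dibromobenzaldehyde F2. This is not stored but diazotised at once (NaNO2, 48% HBr, AcOH, 0 °C) to the arenediazonium bromide F3 and treated with CuBr (Sandmeyer) to come back to the route at 16.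

Second is the Baeyer–Villiger oxidation of step 9, where hydrogen migration to the benzoic acid can compete on the electron-poor, hindered aldehyde. The fallback sets out from 16: MeMgBr (THF, −78 °C) gives the racemic 1-arylethanol F4, and Dess–Martin periodinane (CH2Cl2, rt) gives the aryl methyl ketone F5. Baeyer–Villiger oxidation with CF3CO3H (TFAA, urea·H2O2, Na2HPO4, CH2Cl2), where aryl migrates in preference to methyl and no hydrogen can compete, gives the aryl acetate F6. K2CO3 in MeOH then comes back to the route at 18.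

Third is the sulfation and isolation of the free acid in step 10, where the ionic product is hard to purify and the free hydrogen sulfate is prone to hydrolysis. The fallback sets out from 18: 2,2,2-trichloroethyl chlorosulfate (Et3N, DMAP, THF, rt) gives the neutral, chromatographable aryl 2,2,2-trichloroethyl sulfate diester F7. Zn dust and HCO2NH4 in MeOH (rt; no Pd, so the aryl bromides stay) give the ammonium aryl sulfate F8. The same H+ resin exchange at 0 °C comes back to the route at 20.

**Further compounds**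
F1 | step 8 | 3,5-dibromo-2-[3,4,5-tribromo-2-(2-bromo-4-nitrophenoxy)phenoxy]benzaldehyde | O=Cc1cc(Br)cc(Br)c1Oc1cc(Br)c(Br)c(Br)c1Oc1ccc(cc1Br)[N+](=O)[O-]
F2 | step 8 | 2-[2-(4-amino-2-bromophenoxy)-3,4,5-tribromophenoxy]-3,5-dibromobenzaldehyde | O=Cc1cc(Br)cc(Br)c1Oc1cc(Br)c(Br)c(Br)c1Oc1ccc(N)cc1Br
F3 | step 8 | 3-bromo-4-[2,3,4-tribromo-6-(2,4-dibromo-6-formylphenoxy)phenoxy]benzenediazonium bromide | O=Cc1cc(Br)cc(Br)c1Oc1cc(Br)c(Br)c(Br)c1Oc1ccc(cc1Br)[N+]#N.[Br-]
F4 | step 9 | 1-{3,5-dibromo-2-[3,4,5-tribromo-2-(2,4-dibromophenoxy)phenoxy]phenyl}ethanol (racemic) | CC(O)c1cc(Br)cc(Br)c1Oc1cc(Br)c(Br)c(Br)c1Oc1ccc(Br)cc1Br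
F5 | step 9 | 1-{3,5-dibromo-2-[3,4,5-tribromo-2-(2,4-dibromophenoxy)phenoxy]phenyl}ethanone | CC(=O)c1cc(Br)cc(Br)c1Oc1cc(Br)c(Br)c(Br)c1Oc1ccc(Br)cc1Br
F6 | step 9 | 3,5-dibromo-2-[3,4,5-tribromo-2-(2,4-dibromophenoxy)phenoxy]phenyl acetate | CC(=O)Oc1cc(Br)cc(Br)c1Oc1cc(Br)c(Br)c(Br)c1Oc1ccc(Br)cc1Br
F7 | step 10 | 3,5-dibromo-2-[3,4,5-tribromo-2-(2,4-dibromophenoxy)phenoxy]phenyl 2,2,2-trichloroethyl sulfate | ClC(Cl)(Cl)COS(=O)(=O)Oc1cc(Br)cc(Br)c1Oc1cc(Br)c(Br)c(Br)c1Oc1ccc(Br)cc1Br
F8 | step 10 | ammonium 3,5-dibromo-2-[3,4,5-tribromo-2-(2,4-dibromophenoxy)phenoxy]phenyl sulfate | [NH4+].[O-]S(=O)(=O)Oc1cc(Br)cc(Br)c1Oc1cc(Br)c(Br)c(Br)c1Oc1ccc(Br)cc1Br
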